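**Strategy.** The decalin is opened (eudesmane numbering) to an acyclic (E)-1,5-enyne whose far end is the silyl enol ether of a methyl ketone (8). One cationic gold-catalysed cascade closes ring A by C4–C5 bond formation on the methyl alkyne and ring B by attack of the enol ether carbon C9 on the tertiary C10 cation. It exploits the trans C5–C10 ring fusion with the quaternary, methyl-bearing C10 next to C9H2–C8(=O) in ring B, and it leaves a C3=C4 alkene in ring A as the latent cis-3,4-diol. A chiral digold catalyst sets C5 and C10; C7 hydroxyalkylation, dehydrogenation, α-face dihydroxylation and angeloylation follow.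

Key step: step 4

Remark on numbering: ring A = C1–C5 and C10, ring B = C5–C10; C3 carries the angelate, C4 the tertiary hydroxyl and methyl C15, C10 the angular methyl C14, C8 the ketone, C7 the carbinol carbon C11.

The digold catalyst of step 4 is taken as whichever antipode delivers the (5R,10R) series in a test run.

Step 1
Reactants: 1 trimethyl(prop-1-yn-1-yl)silane; 2 1-bromobut-2-yne
Product: 4 hepta-1,5-diyne, via trimethyl(hepta-1,5-diyn-1-yl)silane 3 (not isolated)
Conditions: n-BuLi, THF, −78 → 0 °C; then 2, −78 °C → rt; then K2CO3 (cat.), MeOH, rt; distillation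
Reagents that add atoms: none
Why: The propargylic lithium reagent from 1 should alkylate the primary propargylic bromide at carbon (SN2), the silyl group blocking the alkyne terminus and disfavouring the allenyl isomer, and methanolysis of the C–Si bond then frees the terminal alkyne (no stereocentre).

Step 2
Reactants: 4 hepta-1,5-diyne; 5 methyl vinyl ketone
Product: 7 (5E)-6-methylundec-5-en-9-yn-2-one, via dimethyl[(1E)-2-methylhept-1-en-5-yn-1-yl]alumane 6 (not isolated)
Conditions: Me3Al, Cp2ZrCl2 (20 mol %), CH2Cl2, 0 °C → rt; excess Me3Al and solvent removed in vacuo; then CuBr·SMe2 (10 mol %), THF, −40 °C, 5; aq NH4Cl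
Reagents that add atoms: trimethylaluminium, C[Al](C)C
Why: Negishi carboalumination should add methyl and aluminium syn across the terminal alkyne only (the internal alkyne reacts far more slowly), which fixes the E trisubstituted alkene, and copper-catalysed conjugate addition of the alkenylalane to the enone transfers the alkenyl group with retention of geometry.

Step 3
Reactants: 7 (5E)-6-methylundec-5-en-9-yn-2-one
Product: 8 tert-butyl(dimethyl){[(5E)-6-methylundeca-1,5-dien-9-yn-2-yl]oxy}silane
Conditions: LiN(iPr)2, THF, −78 °C; then TBSCl, DMPU, −78 → 0 °C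
Reagents that add atoms: tert-butyl(chloro)dimethylsilane, CC(C)(C)[Si](C)(C)Cl
Why: Kinetic deprotonation of a methyl ketone by a hindered lithium amide takes place at the methyl group (C9), and O-silylation traps this terminal enolate as the silyl enol ether.

Step 4
Reactants: 8 tert-butyl(dimethyl){[(5E)-6-methylundeca-1,5-dien-9-yn-2-yl]oxy}silane
Product: 9 (4aR,8aR)-5,8a-dimethyl-3,4,4a,7,8,8a-hexahydronaphthalen-2(1H)-one (trans-fused; eudesmane C5–H α, C10–CH3 β)
Conditions: DTBM-MeO-BIPHEP(AuCl)2 (3 mol %, antipode chosen for the 4aR,8aR configuration of 9), AgSbF6 (6 mol %), i-PrOH (2 equiv), toluene, −20 °C → rt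
Reagents that add atoms: none
Why: The cationic monovalent gold complex activates the C3≡C4 alkyne, the (E)-C5=C10 alkene attacks C4 anti to gold, and in the same chair–chair array the enol ether carbon C9 adds to the developing tertiary C10 cation; i-PrOH then takes the silyl group from the oxocarbenium ion and the released proton cleaves the C3–Au bond to leave the C3=C4 alkene. The reaction type is the gold-catalysed enyne-initiated cationic polyene cyclization, whose enantioselective form uses DTBM-MeO-BIPHEP digold catalysts; silyl enol ethers are established terminators of cationic polycyclizations and established carbon nucleophiles under gold catalysis. Ring A closes 6-endo-dig with respect to the alkyne, ring B closes 6-endo-trig with respect to the enol ether. C5 and C10 are created together: their trans relation follows from anti addition across the E alkene, their absolute configuration from the chiral bisphosphine. The step needs 6-endo attack on the alkyne (secured by the methyl group on C10, which places the cation at the tertiary carbon), carbon instead of oxygen termination (secured by O-silylation and the unhindered terminal CH2) and enantiofacial control (catalyst).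

Step 5
Reactants: 9 (4aR,8aR)-5,8a-dimethyl-3,4,4a,7,8,8a-hexahydronaphthalen-2(1H)-one; 10 acetone
Product: 11 (4aR,8aR)-3-(2-hydroxypropan-2-yl)-5,8a-dimethyl-3,4,4a,7,8,8a-hexahydronaphthalen-2(1H)-one (both epimers at the new centre)
Conditions: LiN(iPr)2, THF, −78 °C; then 10, −78 °C; AcOH quench at −78 °C
Reagents that add atoms: none
Why: Kinetic lithium enolate formation should occur at C7, away from the neopentyl C9 next to the quaternary C10, and aldol addition to acetone follows; the C7 configuration is not controlled and is erased in step 6.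

Step 6
Reactants: 11 (4aR,8aR)-3-(2-hydroxypropan-2-yl)-5,8a-dimethyl-3,4,4a,7,8,8a-hexahydronaphthalen-2(1H)-one
Product: 12 (4aR,8aR)-3-(2-hydroxypropan-2-yl)-5,8a-dimethyl-4a,7,8,8a-tetrahydronaphthalen-2(1H)-one
Conditions: 2-iodoxybenzoic acid (IBX), 4-methoxypyridine N-oxide, DMSO, rt
Reagents that add atoms: none
Why: IBX-mediated α,β-dehydrogenation of a ketone proceeds through its enol, and because C10 carries no hydrogen only the C7 enol can lose a β-hydrogen, so the C6=C7 enone is the only possible regioisomer and the C7 stereocentre disappears.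

Step 7
Reactants: 12 (4aR,8aR)-3-(2-hydroxypropan-2-yl)-5,8a-dimethyl-4a,7,8,8a-tetrahydronaphthalen-2(1H)-one
Product: 13 (4aR,5S,6R,8aR)-5,6-dihydroxy-3-(2-hydroxypropan-2-yl)-5,8a-dimethyl-4a,5,6,7,8,8a-hexahydronaphthalen-2(1H)-one
Conditions: OsO4 (2 mol %), NMO, acetone/H2O, 0 °C → rt; aq Na2SO3
Reagents that add atoms: osmium tetroxide, O=[Os](=O)(=O)=O; N-methylmorpholine N-oxide, C[N+]1([O-])CCOCC1; water, O
Why: Catalytic syn-dihydroxylation with OsO4 should take the electron-rich trisubstituted C3=C4 alkene in preference to the deactivated enone alkene and add from the α face, anti to the axial C10 methyl group, so that C3 (R) and C4 (S) are set together by substrate control.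

Step 8
Reactants: 13 (4aR,5S,6R,8aR)-5,6-dihydroxy-3-(2-hydroxypropan-2-yl)-5,8a-dimethyl-4a,5,6,7,8,8a-hexahydronaphthalen-2(1H)-one; 14 angelic acid
Product: 15 (3R,4S,5R,10R)-3-angeloyloxy-4,11-dihydroxyeudesm-6-en-8-one (CNP0261892.2)
Conditions: 14, 2,4,6-trichlorobenzoyl chloride, Et3N, toluene, rt; then 13, 75 °C
Reagents that add atoms: none
Why: Yamaguchi-type esterification through the mixed anhydride should acylate only the secondary C3 hydroxyl (the other two are tertiary), and leaving out a nucleophilic acyl-transfer catalyst should keep the Z geometry of the angelate; no stereocentre is touched.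

**Compound list**

1 | trimethyl(prop-1-yn-1-yl)silane | CC#C[Si](C)(C)C | starting material
2 | 1-bromobut-2-yne | CC#CCBr | starting material
3 | trimethyl(hepta-1,5-diyn-1-yl)silane | CC#CCCC#C[Si](C)(C)C | intermediate (not isolated)
4 | hepta-1,5-diyne | C#CCCC#CC | intermediate
5 | methyl vinyl ketone (but-3-en-2-one) | CC(=O)C=C | starting material
6 | dimethyl[(1E)-2-methylhept-1-en-5-yn-1-yl]alumane | C[Al](C)/C=C(\C)CCC#CC | intermediate (not isolated)
7 | (5E)-6-methylundec-5-en-9-yn-2-one | CC(=O)CC/C=C(\C)CCC#CC | intermediate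
8 | tert-butyl(dimethyl){[(5E)-6-methylundeca-1,5-dien-9-yn-2-yl]oxy}silane | C=C(O[Si](C)(C)C(C)(C)C)CC/C=C(\C)CCC#CC | intermediate
9 | (4aR,8aR)-5,8a-dimethyl-3,4,4a,7,8,8a-hexahydronaphthalen-2(1H)-one | C1CC[C@]2(C)CC(=O)CC[C@H]2C(C)=1 | intermediate
10 | acetone | CC(C)=O | starting material
11 | (4aR,8aR)-3-(2-hydroxypropan-2-yl)-5,8a-dimethyl-3,4,4a,7,8,8a-hexahydronaphthalen-2(1H)-one, both C-3 epimers (centre left open in the SMILES) | C1CC[C@]2(C)CC(=O)C(C(C)(C)O)C[C@H]2C(C)=1 | intermediate
12 | (4aR,8aR)-3-(2-hydroxypropan-2-yl)-5,8a-dimethyl-4a,7,8,8a-tetrahydronaphthalen-2(1H)-one | C1CC[C@]2(C)CC(=O)C(C(C)(C)O)=C[C@H]2C(C)=1 | intermediate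
13 | (4aR,5S,6R,8aR)-5,6-dihydroxy-3-(2-hydroxypropan-2-yl)-5,8a-dimethyl-4a,5,6,7,8,8a-hexahydronaphthalen-2(1H)-one | O[C@@H]1CC[C@]2(C)CC(=O)C(C(C)(C)O)=C[C@H]2[C@]1(C)O | intermediate
14 | angelic acid, (2Z)-2-methylbut-2-enoic acid | C/C=C(/C)C(=O)O | starting material
15 | (3R,4S,5R,10R)-3-angeloyloxy-4,11-dihydroxyeudesm-6-en-8-one | C/C=C(/C)C(=O)O[C@@H]1CC[C@]2(C)CC(=O)C(C(C)(C)O)=C[C@H]2[C@]1(C)O | target

**Totals.** Total step count: 8. Longest linear sequence: 8 steps (1 and 2 to 15).

**Steps most likely to fail**

Step 4. The chiral gold complex may discriminate poorly between the two enantiomeric chair–chair folds in this 6-endo manifold, which has not been tested with a methyl alkyne and an enol ether terminator; loss of the silyl group before termination is a second, smaller risk. The fallback sets out from 8 and comes back at 9, and it obtains the enantiomer by resolution instead of catalyst control. Compound 8 is cyclised with the achiral complex (2-biphenylyl)(t-Bu)2PAu(NCMe)SbF6 (i-PrOH, CH2Cl2, rt) to the racemic ketone, that is 9 together with (4aS,8aS)-5,8a-dimethyl-3,4,4a,7,8,8a-hexahydronaphthalen-2(1H)-one F1. Ketalisation of the racemate with (1R,2R)-1,2-diphenylethane-1,2-diol (PPTS, benzene, reflux with removal of water) should give two diastereomers, the (4R,5R)-4,5-diphenyl-1,3-dioxolane spiroketal of 9 F2 and the corresponding spiroketal of the mirror-image ketone F3. These are separated by crystallisation or chromatography, and hydrolysis of F2 (aq HCl, THF, rt) returns 9.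

Step 6. Enolisation toward the hindered, fully substituted C7 may be slow, the tertiary carbinol may lose water, and the new enone double bond may move into conjugation with ring A through the doubly allylic C5–H. The fallback sets out from 11 and comes back at 13, and it forms the enone and the C11 hydroxyl by an ene reaction after ring A has been dihydroxylated. Dehydration of 11 (SOCl2, pyridine, 0 °C; then DBU to bring all material into conjugation) should give (4aR,8aR)-5,8a-dimethyl-3-(propan-2-ylidene)-3,4,4a,7,8,8a-hexahydronaphthalen-2(1H)-one F4. Dihydroxylation as in step 7 gives (4aR,5S,6R,8aR)-5,6-dihydroxy-5,8a-dimethyl-3-(propan-2-ylidene)octahydronaphthalen-2(1H)-one F5. A Schenck ene reaction with singlet oxygen (O2, tetraphenylporphyrin, visible light, CH2Cl2, 0 °C) then follows; for an s-cis alkylidene ketone it removes the ring hydrogen geminal to the carbonyl (C6–H) and places oxygen on C11, giving (4aR,5S,6R,8aR)-3-(2-hydroperoxypropan-2-yl)-5,6-dihydroxy-5,8a-dimethyl-4a,5,6,7,8,8a-hexahydronaphthalen-2(1H)-one F6. Reduction with PPh3 gives 13.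

Step 8. The Z acyl unit may isomerise to the tiglate during activation or acyl transfer, and acylation of the hindered axial C3 hydroxyl may stall. The fallback sets out from 13 and comes back at 15, and it builds the Z double bond on the ester instead of transferring a preformed angeloyl group. Acylation of the C3 hydroxyl with 2-(diphenoxyphosphoryl)propanoic acid (N,N'-dicyclohexylcarbodiimide, DMAP, CH2Cl2, 0 °C → rt) should give the C3 2-(diphenoxyphosphoryl)propanoate of 13 F7. A Z-selective Horner–Wadsworth–Emmons olefination (Ando variant) with acetaldehyde (NaI, DBU, THF, 0 °C) then gives 15.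

**Further compounds**

F1 | step 4 | (4aS,8aS)-5,8a-dimethyl-3,4,4a,7,8,8a-hexahydronaphthalen-2(1H)-one (mirror image of 9) | C1CC[C@@]2(C)CC(=O)CC[C@@H]2C(C)=1
F2 | step 4 | (4R,5R)-4,5-diphenyl-1,3-dioxolane spiroketal of 9 at the ketone carbon | C1CC[C@]2(C)CC3(CC[C@H]2C(C)=1)O[C@H](c4ccccc4)[C@@H](c4ccccc4)O3
F3 | step 4 | (4R,5R)-4,5-diphenyl-1,3-dioxolane spiroketal of the mirror-image ketone F1 | C1CC[C@@]2(C)CC3(CC[C@@H]2C(C)=1)O[C@H](c4ccccc4)[C@@H](c4ccccc4)O3
F4 | step 6 | (4aR,8aR)-5,8a-dimethyl-3-(propan-2-ylidene)-3,4,4a,7,8,8a-hexahydronaphthalen-2(1H)-one | C1CC[C@]2(C)CC(=O)C(=C(C)C)C[C@H]2C(C)=1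
F5 | step 6 | (4aR,5S,6R,8aR)-5,6-dihydroxy-5,8a-dimethyl-3-(propan-2-ylidene)octahydronaphthalen-2(1H)-one | O[C@@H]1CC[C@]2(C)CC(=O)C(=C(C)C)C[C@H]2[C@]1(C)O
F6 | step 6 | (4aR,5S,6R,8aR)-3-(2-hydroperoxypropan-2-yl)-5,6-dihydroxy-5,8a-dimethyl-4a,5,6,7,8,8a-hexahydronaphthalen-2(1H)-one | O[C@@H]1CC[C@]2(C)CC(=O)C(C(C)(C)OO)=C[C@H]2[C@]1(C)O
F7 | step 8 | C3 2-(diphenoxyphosphoryl)propanoate of 13 (phosphonate α-carbon unassigned) | CC(C(=O)O[C@@H]1CC[C@]2(C)CC(=O)C(C(C)(C)O)=C[C@H]2[C@]1(C)O)P(=O)(Oc1ccccc1)Oc1ccccc1
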